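**Plan**

1. Numbering (drimane type): ring A is C1–C5 and C10, ring B is C5–C10; C4 carries the gem-dimethyl group, C5=C6 is the alkene, C8 is CH–CH3, C9 is the quaternary carbon, C10 the ring-fusion CH, C11 the benzylic CH2.
2. Retrosynthesis: the hydroxy-methoxy-quinone goes back to a 2,3,5,6-tetramethoxyphenyl ring, the C5=C6 alkene to a C6 ketone and the 9-methyl to a 9-formyl group. Because C9 is bonded to C8 and C10 and both are β to C6, ring B is a 4,4-disubstituted cyclohexanone. It is cut at C8–C9 and C9–C10 into the cross-conjugated dienone C10=C5–C6(=O)–C7=C8 and an aldehyde whose α-carbon is C9.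
3. Further cuts: C5–C6 (vinyllithium from 2,2-dimethylcyclohexanone plus crotonaldehyde) and the aryl–chain bond (aryllithium plus oxetane).
4. Forward: ring A is bought; the dienone (three steps) and the aldehyde (two steps) are joined and ring B is closed in one operation by two successive Michael additions; then formyl to methyl, ketone to alkene, arene to quinone.
5. Stereochemistry: C8 comes from the chiral primary amine catalyst; C9 and C10 follow from the chair-like ring closure relative to C8, reinforced thermodynamically; C5 and C6 are only transient stereocentres.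

Key step: step 6

Assumption: one of the two pseudoenantiomeric primary amines, quinidine- or quinine-derived, is taken to give the 8S sense in step 6; whichever does so is used.

**Route**

Step 1
Reactants: 1 2,2-dimethylcyclohexan-1-one
Product: 2 2,2-dimethylcyclohexanone 2,4,6-triisopropylbenzenesulfonylhydrazone (E)
Conditions: 2,4,6-(i-Pr)3C6H2SO2NHNH2, HCl (cat.), THF, 23 °C
Reagents that add atoms: 2,4,6-tri(propan-2-yl)benzenesulfonohydrazide CC(C)c1cc(C(C)C)c(S(=O)(=O)NN)c(C(C)C)c1
Why: Sulfonylhydrazone condensation of a ketone, which places the N–N bond anti to the quaternary carbon and so sets up the only available α-CH2 for the Shapiro reaction.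

Step 2
Reactants: 2 2,2-dimethylcyclohexanone 2,4,6-triisopropylbenzenesulfonylhydrazone; 3 (E)-but-2-enal
Product: 5 (E)-1-(6,6-dimethylcyclohex-1-en-1-yl)but-2-en-1-ol (racemic), via 6,6-dimethylcyclohex-1-enyllithium 4 (not isolated)
Conditions: n-BuLi (2.2 equiv), THF, −78 → 0 °C; then 3, −78 °C; H2O
Reagents that add atoms: none
Why: Shapiro reaction of the trisylhydrazone gives the vinyllithium regiospecifically, and its 1,2-addition to the enal forms the C5–C6 bond; the carbinol centre is oxidized away in the next step.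

Step 3
Reactants: 5 (E)-1-(6,6-dimethylcyclohex-1-en-1-yl)but-2-en-1-ol
Product: 6 (E)-1-(6,6-dimethylcyclohex-1-en-1-yl)but-2-en-1-one
Conditions: MnO2 (activated, excess), CH2Cl2, 23 °C
Reagents that add atoms: none
Why: MnO2 oxidation of a doubly allylic alcohol gives the cross-conjugated dienone without touching either alkene.

Step 4
Reactants: 7 1,2,4,5-tetramethoxybenzene; 8 oxetane
Product: 10 3-(2,3,5,6-tetramethoxyphenyl)propan-1-ol, via 2,3,5,6-tetramethoxyphenyllithium 9 (not isolated)
Conditions: n-BuLi, THF, 0 → 23 °C; then 8, BF3·OEt2, −78 °C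
Reagents that add atoms: none
Why: Directed ortho-lithiation at the CH flanked by two methoxy groups, followed by BF3-promoted ring opening of oxetane by the aryllithium, installs the three-carbon chain in one operation.

Step 5
Reactants: 10 3-(2,3,5,6-tetramethoxyphenyl)propan-1-ol
Product: 11 3-(2,3,5,6-tetramethoxyphenyl)propanal
Conditions: Dess–Martin periodinane, CH2Cl2, 0 → 23 °C
Reagents that add atoms: none
Why: Dess–Martin oxidation of a primary alcohol stops at the aldehyde and is compatible with the electron-rich arene.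

Step 6
Reactants: 6 (E)-1-(6,6-dimethylcyclohex-1-en-1-yl)but-2-en-1-one; 11 3-(2,3,5,6-tetramethoxyphenyl)propanal
Product: 13 (5S,8S,9S,10R)-9-formyl-4,4,8-trimethyl-9-(2,3,5,6-tetramethoxybenzyl)-trans-decalin-6-one, via mono-Michael keto aldehyde 12 (not isolated)
Conditions: 9-amino-9-deoxy-epi-quinidine or 9-amino-9-deoxy-epi-quinine (20 mol %, whichever delivers (8S)-13), CF3CO2H (40 mol %), toluene, 40 °C, 11 (1.5 equiv) added slowly; then DBU (20 mol %), 23 °C
Reagents that add atoms: none
Why: Proposed new method: the primary amine condenses with 11 to an E-enamine that adds to C8 of the crotonyl arm of 6, held by hydrogen bonding at the protonated quinuclidine (C8–C9); the α-branched aldehyde 12 so formed recondenses with the amine to a tetrasubstituted enamine that attacks C10 of the cyclohexenyl arm (C9–C10), after which the C5=C6 enol is protonated and the iminium ion hydrolysed. The closest known reaction types are amine-catalysed [5+1] double Michael annulations of divinyl ketones with doubly stabilized carbon acids and primary-amine enamine Michael additions of α-branched aldehydes that create quaternary carbons; a plain aldehyde as the one-carbon partner of a divinyl ketone has not been shown. Ring B closes in the 6-endo-trig mode through a chair-like transition state. C8 is set by the catalyst in the intermolecular addition; C9 and C10 follow from the chair, in which the 8-methyl group, C1 and the arylmethyl group are equatorial and the slim enamine carbon (later the formyl group) is axial, an arrangement that reversibility of the second addition also favours thermodynamically; C5 is set by DBU equilibration to the trans ring fusion. The step needs site selectivity between the two enone arms and suppression of aldehyde self-condensation: the disubstituted crotonyl alkene is far less hindered than the ring alkene and should react first, slow addition keeps the concentration of 11 low, and the quaternary formyl group of 13 cannot enolize or close by aldol reaction to anything but a four-membered ring.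

Step 7
Reactants: 13 (5S,8S,9S,10R)-9-formyl-4,4,8-trimethyl-9-(2,3,5,6-tetramethoxybenzyl)-trans-decalin-6-one
Product: 14 (5S,8S,9S,10R)-9-(1,3-dithiolan-2-yl)-4,4,8-trimethyl-9-(2,3,5,6-tetramethoxybenzyl)-trans-decalin-6-one
Conditions: HSCH2CH2SH (1.2 equiv), BF3·OEt2 (0.3 equiv), CH2Cl2, −20 → 0 °C
Reagents that add atoms: ethane-1,2-dithiol SCCS
Why: Chemoselective dithioacetalization of the aldehyde, since a dithiolane at C6 would place one sulfur syn-axial to the axial C4 methyl group and the other against the equatorial one, so the ketone should stay free.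

Step 8
Reactants: 14 (5S,8S,9S,10R)-9-(1,3-dithiolan-2-yl)-4,4,8-trimethyl-9-(2,3,5,6-tetramethoxybenzyl)-trans-decalin-6-one
Product: 15 (5S,8S,9R,10R)-4,4,8,9-tetramethyl-9-(2,3,5,6-tetramethoxybenzyl)-trans-decalin-6-one
Conditions: Raney Ni (W-2, pre-aged in acetone), EtOH, reflux
Reagents that add atoms: none
Why: Mozingo desulfurization turns the dithiolane carbon into the 9-methyl group, and acetone-deactivated Raney Ni is the usual way to spare a ketone.

Step 9
Reactants: 15 (5S,8S,9R,10R)-4,4,8,9-tetramethyl-9-(2,3,5,6-tetramethoxybenzyl)-trans-decalin-6-one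
Product: 16 (5S,6S,8S,9R,10R)-4,4,8,9-tetramethyl-9-(2,3,5,6-tetramethoxybenzyl)-trans-decalin-6-ol (axial OH)
Conditions: LiBH(s-Bu)3, THF, −78 → 0 °C; then NaOH, H2O2
Reagents that add atoms: none
Why: Hydride reduction of a cyclohexanone in which the bulky borohydride attacks C6 along the equatorial trajectory, away from the axial C4 methyl group, to give the axial alcohol anti-periplanar to H-5.

Step 10
Reactants: 16 (5S,6S,8S,9R,10R)-4,4,8,9-tetramethyl-9-(2,3,5,6-tetramethoxybenzyl)-trans-decalin-6-ol
Product: 18 (8S,9R,10S)-4,4,8,9-tetramethyl-9-(2,3,5,6-tetramethoxybenzyl)-octal-5-ene (C5=C6), via C6 dichlorophosphate 17 (not isolated)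
Conditions: POCl3, pyridine, 0 → 80 °C
Reagents that add atoms: none
Why: POCl3/pyridine dehydration, an anti E2 elimination of the axial dichlorophosphate in which loss of the tertiary anti-periplanar H-5 gives the more substituted (Zaitsev) alkene and relieves the syn-axial clash with the C4 methyl group.

Step 11
Reactants: 18 (8S,9R,10S)-4,4,8,9-tetramethyl-9-(2,3,5,6-tetramethoxybenzyl)-octal-5-ene
Product: 19 2,5-dimethoxy-3-alkyl-1,4-benzoquinone (alkyl = the decalinylmethyl group of 18)
Conditions: (NH4)2Ce(NO3)6, MeCN/H2O, 0 °C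
Reagents that add atoms: water O
Why: Oxidative demethylation of a para-dimethoxyarene to the quinone, in which water attacks the methoxy-bearing ring carbons of the arene radical cation; the two para pairs are equivalent by symmetry and the trisubstituted alkene is not touched at 0 °C.

Step 12
Reactants: 19 2,5-dimethoxy-3-alkyl-1,4-benzoquinone
Product: 20 2-hydroxy-5-methoxy-3-{[(1R,2S,8aS)-1,2,5,5-tetramethyl-1,2,3,5,6,7,8,8a-octahydronaphthalen-1-yl]methyl}cyclohexa-2,5-diene-1,4-dione (target)
Conditions: KOH, MeOH/H2O, 23 °C; then 1 M HCl, 0 °C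
Reagents that add atoms: potassium hydroxide [K+].[OH-]
Why: Vinylogous ester hydrolysis by addition–elimination, selective for the methoxy group next to the alkyl substituent (twisted out of conjugation), and the hydroxyquinone anion formed resists a second exchange; base is chosen over acid to protect the C5=C6 alkene.

**Compound list**

1 | 2,2-dimethylcyclohexan-1-one | CC1(C)CCCCC1=O | starting material
2 | (E)-N'-(2,2-dimethylcyclohexylidene)-2,4,6-tri(propan-2-yl)benzenesulfonohydrazide | CC(C)c1cc(C(C)C)c(S(=O)(=O)N/N=C2\CCCCC2(C)C)c(C(C)C)c1 | intermediate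
3 | (E)-but-2-enal (crotonaldehyde) | C/C=C/C=O | starting material
4 | (6,6-dimethylcyclohex-1-en-1-yl)lithium | [Li]C1=CCCCC1(C)C | intermediate
5 | (E)-1-(6,6-dimethylcyclohex-1-en-1-yl)but-2-en-1-ol, racemic | C/C=C/C(O)C1=CCCCC1(C)C | intermediate
6 | (E)-1-(6,6-dimethylcyclohex-1-en-1-yl)but-2-en-1-one | C/C=C/C(=O)C1=CCCCC1(C)C | intermediate
7 | 1,2,4,5-tetramethoxybenzene | COc1cc(OC)c(OC)cc1OC | starting material
8 | oxetane | C1COC1 | starting material
9 | (2,3,5,6-tetramethoxyphenyl)lithium | [Li]c1c(OC)c(OC)cc(OC)c1OC | intermediate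
10 | 3-(2,3,5,6-tetramethoxyphenyl)propan-1-ol | COc1cc(OC)c(OC)c(CCCO)c1OC | intermediate
11 | 3-(2,3,5,6-tetramethoxyphenyl)propanal | COc1cc(OC)c(OC)c(CCC=O)c1OC | intermediate
12 | (3S)-5-(6,6-dimethylcyclohex-1-en-1-yl)-3-methyl-5-oxo-2-[(2,3,5,6-tetramethoxyphenyl)methyl]pentanal (C2 not assigned, erased on ring closure) | COc1cc(OC)c(OC)c(CC(C=O)[C@@H](C)CC(=O)C2=CCCCC2(C)C)c1OC | intermediate
13 | (1S,2S,4aS,8aR)-2,5,5-trimethyl-4-oxo-1-[(2,3,5,6-tetramethoxyphenyl)methyl]decahydronaphthalene-1-carbaldehyde (trans-fused; 8-CH3 and 9-CHO cis, H-10 anti to CHO) | COc1cc(OC)c(OC)c(C[C@@]2(C=O)[C@@H]3CCCC(C)(C)[C@H]3C(=O)C[C@@H]2C)c1OC | intermediate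
14 | (3S,4S,4aR,8aS)-4-(1,3-dithiolan-2-yl)-3,8,8-trimethyl-4-[(2,3,5,6-tetramethoxyphenyl)methyl]octahydronaphthalen-1(2H)-one | COc1cc(OC)c(OC)c(C[C@@]2(C4SCCS4)[C@@H]3CCCC(C)(C)[C@H]3C(=O)C[C@@H]2C)c1OC | intermediate
15 | (3S,4R,4aR,8aS)-3,4,8,8-tetramethyl-4-[(2,3,5,6-tetramethoxyphenyl)methyl]octahydronaphthalen-1(2H)-one | COc1cc(OC)c(OC)c(C[C@@]2(C)[C@@H]3CCCC(C)(C)[C@H]3C(=O)C[C@@H]2C)c1OC | intermediate
16 | (1S,3S,4R,4aR,8aS)-3,4,8,8-tetramethyl-4-[(2,3,5,6-tetramethoxyphenyl)methyl]decahydronaphthalen-1-ol (axial OH, anti to H-8a) | COc1cc(OC)c(OC)c(C[C@@]2(C)[C@@H]3CCCC(C)(C)[C@H]3[C@@H](O)C[C@@H]2C)c1OC | intermediate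
17 | dichlorophosphate ester of 16 at the ring hydroxyl | COc1cc(OC)c(OC)c(C[C@@]2(C)[C@@H]3CCCC(C)(C)[C@H]3[C@@H](OP(=O)(Cl)Cl)C[C@@H]2C)c1OC | intermediate
18 | 1,2,4,5-tetramethoxy-3-{[(1R,2S,8aS)-1,2,5,5-tetramethyl-1,2,3,5,6,7,8,8a-octahydronaphthalen-1-yl]methyl}benzene | COc1cc(OC)c(OC)c(C[C@@]2(C)[C@@H]3CCCC(C)(C)C3=CC[C@@H]2C)c1OC | intermediate
19 | 2,5-dimethoxy-3-{[(1R,2S,8aS)-1,2,5,5-tetramethyl-1,2,3,5,6,7,8,8a-octahydronaphthalen-1-yl]methyl}cyclohexa-2,5-diene-1,4-dione | COC1=CC(=O)C(OC)=C(C[C@@]2(C)[C@@H]3CCCC(C)(C)C3=CC[C@@H]2C)C1=O | intermediate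
20 | 2-hydroxy-5-methoxy-3-{[(1R,2S,8aS)-1,2,5,5-tetramethyl-1,2,3,5,6,7,8,8a-octahydronaphthalen-1-yl]methyl}cyclohexa-2,5-diene-1,4-dione | COC1=CC(=O)C(O)=C(C[C@@]2(C)[C@@H]3CCCC(C)(C)C3=CC[C@@H]2C)C1=O | target

**Step count**

Total: 12 steps. Longest linear sequence: 10 steps (1, 2, 3, 6, 7, 8, 9, 10, 11, 12); the aldehyde branch (4, 5) joins at step 6.

**Steps most likely to fail**

Step 6. The intermolecular enamine addition to the β-methyl enone may be too slow, so that self-condensation of the aldehyde takes over. The hindered α-branched enamine may fail to close onto C10, or facial control at C8 may be poor. The fallback is stepwise, auxiliary-controlled and uses known chemistry; it sets out from 11 and returns at 13. Aldehyde 11 is condensed with (S)-1-amino-2-(methoxymethyl)pyrrolidine to the SAMP hydrazone F1. Its lithium azaenolate (LiN(i-Pr)2, THF, −78 °C) adds to methyl (E)-but-2-enoate to give the hydrazone ester F2, with C8 set by the auxiliary. MeNH(OMe)·HCl with i-PrMgCl converts the ester into the Weinreb amide F3, and vinyllithium 4 (generated from 2 as in step 2) gives the hydrazone enone F4. Two-phase aqueous oxalic acid releases aldehyde 12, now isolated. Ring B is then closed by an intramolecular Stork enamine Michael addition (pyrrolidine, toluene, reflux; aqueous AcOH; DBU) to give 13. If the auxiliary sense is opposite, the enantiomeric RAMP reagent is used.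

Step 10. Elimination may go toward C7 instead of C5 (loss of regiocontrol in the E2 step), or substitution or cationic rearrangement may occur at C6. The fallback sets out from 15 and returns at 18. The ketone is triflated under cationic, Zaitsev-type conditions (Tf2O, 2,6-di-tert-butyl-4-methylpyridine, CH2Cl2) to the more substituted C5=C6 enol triflate F5. Its C–O bond is reduced with Pd(OAc)2, PPh3, Bu3N and HCO2H in DMF at 60 °C to give 18. This replaces elimination from an alcohol by formate reduction of a vinyl triflate, but the C4 methyl groups may disfavour this enol isomer, so the regiochemistry would have to be checked here as well.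

Step 7. The axial neopentyl aldehyde may react so slowly that the C6 ketone is thioketalized as well (loss of chemoselectivity). The fallback sets out from 13 and returns at 18, bypassing 14–16. Both carbonyl groups are reduced with LiBH(s-Bu)3 to the diol F6 (axial 6-OH). The primary alcohol alone is re-oxidized with TEMPO/PhI(OAc)2 to the hydroxy aldehyde F7. POCl3/pyridine dehydration gives the C5=C6 ene aldehyde F8. Wolff–Kishner reduction (N2H4·H2O, KOH, diethylene glycol, 200 °C, Huang-Minlon procedure) converts the formyl group into the 9-methyl group of 18.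

**Further compounds**

F1 | step 6 | (E)-N-[(2S)-2-(methoxymethyl)pyrrolidin-1-yl]-3-(2,3,5,6-tetramethoxyphenyl)propan-1-imine | COC[C@@H]1CCCN1/N=C/CCc1c(OC)c(OC)cc(OC)c1OC
F2 | step 6 | methyl (3S)-5-{[(2S)-2-(methoxymethyl)pyrrolidin-1-yl]imino}-3-methyl-4-[(2,3,5,6-tetramethoxyphenyl)methyl]pentanoate (C4 not assigned) | COC[C@@H]1CCCN1/N=C/C(Cc1c(OC)c(OC)cc(OC)c1OC)[C@@H](C)CC(=O)OC
F3 | step 6 | (3S)-N-methoxy-5-{[(2S)-2-(methoxymethyl)pyrrolidin-1-yl]imino}-N,3-dimethyl-4-[(2,3,5,6-tetramethoxyphenyl)methyl]pentanamide (C4 not assigned) | COC[C@@H]1CCCN1/N=C/C(Cc1c(OC)c(OC)cc(OC)c1OC)[C@@H](C)CC(=O)N(C)OC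
F4 | step 6 | (3S)-1-(6,6-dimethylcyclohex-1-en-1-yl)-5-{[(2S)-2-(methoxymethyl)pyrrolidin-1-yl]imino}-3-methyl-4-[(2,3,5,6-tetramethoxyphenyl)methyl]pentan-1-one (C4 not assigned) | COC[C@@H]1CCCN1/N=C/C(Cc1c(OC)c(OC)cc(OC)c1OC)[C@@H](C)CC(=O)C2=CCCCC2(C)C
F5 | step 10 | (3S,4R,4aS)-3,4,8,8-tetramethyl-4-[(2,3,5,6-tetramethoxyphenyl)methyl]-2,3,4,4a,5,6,7,8-octahydronaphthalen-1-yl trifluoromethanesulfonate | COc1cc(OC)c(OC)c(C[C@@]2(C)[C@@H]3CCCC(C)(C)C3=C(OS(=O)(=O)C(F)(F)F)C[C@@H]2C)c1OC
F6 | step 7 | (1S,3S,4S,4aR,8aS)-4-(hydroxymethyl)-3,8,8-trimethyl-4-[(2,3,5,6-tetramethoxyphenyl)methyl]decahydronaphthalen-1-ol | COc1cc(OC)c(OC)c(C[C@@]2(CO)[C@@H]3CCCC(C)(C)[C@H]3[C@@H](O)C[C@@H]2C)c1OC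
F7 | step 7 | (1S,2S,4S,4aS,8aR)-4-hydroxy-2,5,5-trimethyl-1-[(2,3,5,6-tetramethoxyphenyl)methyl]decahydronaphthalene-1-carbaldehyde | COc1cc(OC)c(OC)c(C[C@@]2(C=O)[C@@H]3CCCC(C)(C)[C@H]3[C@@H](O)C[C@@H]2C)c1OC
F8 | step 7 | (1S,2S,8aR)-2,5,5-trimethyl-1-[(2,3,5,6-tetramethoxyphenyl)methyl]-1,2,3,5,6,7,8,8a-octahydronaphthalene-1-carbaldehyde | COc1cc(OC)c(OC)c(C[C@@]2(C=O)[C@@H]3CCCC(C)(C)C3=CC[C@@H]2C)c1OC
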